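**Retrosynthetic overview**
1. Target ⇐ removal of a tosyl group ⇐ B-alkyl Suzuki–Miyaura coupling at C6 of ring A with an (S)-configured homoallylic iodide; the side-chain stereocentre comes from a copper-catalysed asymmetric SN2′ alkylation.
2. (3R)-Chromanol ⇐ CBS reduction of a chroman-3-one ⇐ Baeyer–Villiger oxidation of a 2H-chromene-3-carbaldehyde, whose formyl carbon is the placeholder for the C3 oxygen.
3. Ring C (the dihydropyran) is the only ring made; rings A and B are bought. It is closed through C3–C4 by a domino oxa-Michael/aldol condensation of a 3-aroyl-2-hydroxybenzaldehyde with 3-methylbut-2-enal: O1–C2 forms first, then C3–C4 closes the ring.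
4. Enabling feature: on ring A the oxygen O1 (on C8a) lies between the C8 aroyl carbon and C4a. With C4 as a formyl group this is a salicylaldehyde, so the phenoxide carries in the quaternary C2 (gem-dimethyl) and places the C3 enolate next to C4. The same C8 ketone, ortho to O1 and to the C7 oxygen, unmasks these two oxygens one after the other by chelation-controlled demethylation.
5. Aldehyde ⇐ ortho-formylation ⇐ mono-demethylation ⇐ Friedel–Crafts aroylation of 1,3,5-trimethoxybenzene.

Key step: step 5

Abbreviations: Ts = 4-methylbenzenesulfonyl; TBDPS = tert-butyldiphenylsilyl; ring A = benzene ring of the chroman, ring B = 3-hydroxyphenyl ring, ring C = dihydropyran ring.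
Remark: the absolute sense of induction in step 13 is fixed by ligand choice; the phosphoramidite antipode that delivers the (S)-configured ether is the one used.

**Step 1**
Reactants: 1 3-hydroxybenzoic acid
Product: 2 3-(tosyloxy)benzoic acid
Conditions: TsCl (1.1 equiv), NaOH (aq., 3 equiv), THF, 0 °C to rt; then aq. HCl
Reagents that add atoms: 4-methylbenzenesulfonyl chloride, Cc1ccc(cc1)S(Cl)(=O)=O
Why: Schotten–Baumann O-sulfonylation of the phenoxide, any mixed anhydride at the carboxylate being hydrolysed back; the aryl tosylate is chosen because it should survive AlCl3, BCl3, TiCl4, peracid and carbonate base until step 17.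

**Step 2**
Reactants: 2 3-(tosyloxy)benzoic acid; 3 1,3,5-trimethoxybenzene
Product: 5 (2,4,6-trimethoxyphenyl)[3-(tosyloxy)phenyl]methanone, via acid chloride 4 (not isolated)
Conditions: (COCl)2 (1.2 equiv), DMF (cat.), CH2Cl2, 0 °C to rt, evaporate; then 3, AlCl3 (1.2 equiv), CH2Cl2, 0 °C
Reagents that add atoms: none
Why: Friedel–Crafts acylation of the threefold activated arene, whose three free positions are equivalent, by the acid chloride made in situ; the new ketone deactivates the product against a second acylation.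

**Step 3**
Reactants: 5 (2,4,6-trimethoxyphenyl)[3-(tosyloxy)phenyl]methanone
Product: 6 (2-hydroxy-4,6-dimethoxyphenyl)[3-(tosyloxy)phenyl]methanone
Conditions: BCl3 (1.2 equiv), CH2Cl2, −78 to 0 °C; then H2O
Reagents that add atoms: none
Why: Chelation-controlled ether cleavage, in which BCl3 binds the ketone oxygen and one ortho methoxy oxygen in a six-membered chelate and chloride removes only that methyl group, so the second ortho and the para methoxy group should remain with about one equivalent of reagent.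

**Step 4**
Reactants: 6 (2-hydroxy-4,6-dimethoxyphenyl)[3-(tosyloxy)phenyl]methanone
Product: 7 2-hydroxy-4,6-dimethoxy-3-[3-(tosyloxy)benzoyl]benzaldehyde
Conditions: Cl2CHOMe (1.5 equiv), TiCl4 (2.5 equiv), CH2Cl2, −20 to 0 °C; then H2O
Reagents that add atoms: dichloro(methoxy)methane, COC(Cl)Cl; water, O
Why: Rieche formylation, in which the titanium phenoxide delivers the electrophile to the only ring position ortho to the phenol (between OH and OMe) and hydrolysis of the α-chloro ether releases the aldehyde.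

**Step 5**
Reactants: 7 2-hydroxy-4,6-dimethoxy-3-[3-(tosyloxy)benzoyl]benzaldehyde; 8 3-methylbut-2-enal
Product: 10 5,7-dimethoxy-2,2-dimethyl-8-[3-(tosyloxy)benzoyl]-2H-chromene-3-carbaldehyde, via oxa-Michael adduct 9 (not isolated)
Conditions: 8 (3 equiv), K2CO3 (0.5 equiv), 1,4-dioxane, 100 °C
Reagents that add atoms: none
Why: K2CO3 turns 7 into its phenoxide, which adds reversibly to C3 of the enal (oxa-Michael; forms O1–C2 and the quaternary C2); the enolate carbon so formed (C3 of the target) attacks the neighbouring formyl carbon (C4) in an intramolecular aldol addition, and E1cB loss of water makes the sequence irreversible and leaves the conjugated 2H-chromene-3-carbaldehyde. The closest known reaction type is the base-mediated domino oxa-Michael/aldol condensation of salicylaldehydes with α,β-unsaturated aldehydes, which is documented for 3-methylbut-2-enal. Ring C is closed by the C3–C4 bond in a 6-(enolexo)-exo-trig mode. No stereocentre is formed, since C3 and C4 end as sp2 carbons; C3 is set in step 7. The step needs O- over C-attack, 1,4- over 1,2-addition and ring closure faster than enal self-condensation: 7 has a single phenol whose ortho and para ring positions are all substituted (so no Knoevenagel/electrocyclisation chromenylation), neither carbonyl group of 7 is enolisable, and only the adduct at O1 has an electrophile (C4) within reach, so unproductive additions revert.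

**Step 6**
Reactants: 10 5,7-dimethoxy-2,2-dimethyl-8-[3-(tosyloxy)benzoyl]-2H-chromene-3-carbaldehyde
Product: 12 5,7-dimethoxy-2,2-dimethyl-8-[3-(tosyloxy)benzoyl]chroman-3-one, via enol formate 11 (not isolated)
Conditions: mCPBA (1.3 equiv), CH2Cl2, 0 °C to rt; then K2CO3 (0.1 equiv), MeOH, 0 °C
Reagents that add atoms: 3-chloroperoxybenzoic acid, OOC(=O)c1cccc(Cl)c1
Why: Baeyer–Villiger oxidation of the α,β-unsaturated aldehyde with migration of the alkenyl carbon gives the enol formate, and mild methanolysis releases the C3 ketone; the hindered diaryl ketone and the acceptor-substituted C3=C4 bond should react more slowly with the peracid.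

**Step 7**
Reactants: 12 5,7-dimethoxy-2,2-dimethyl-8-[3-(tosyloxy)benzoyl]chroman-3-one
Product: 13 [(3R)-3-hydroxy-5,7-dimethoxy-2,2-dimethylchroman-8-yl][3-(tosyloxy)phenyl]methanone
Conditions: (S)-2-methyl-CBS-oxazaborolidine [(S)-1-methyl-3,3-diphenyltetrahydro-1H,3H-pyrrolo[1,2-c][1,3,2]oxazaborole] (0.2 equiv), catecholborane (2 equiv), toluene, −78 to −40 °C; then MeOH, H2O
Reagents that add atoms: none
Why: Corey–Bakshi–Shibata reduction, in which the ketone binds the (S)-oxazaborolidine with the quaternary C2 side as the large and the C4 methylene as the small substituent, so hydride should be delivered to the face that gives the (3R)-alcohol; the diaryl ketone, flanked by two ortho oxygens, is too hindered to compete at low temperature.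

**Step 8**
Reactants: 13 [(3R)-3-hydroxy-5,7-dimethoxy-2,2-dimethylchroman-8-yl][3-(tosyloxy)phenyl]methanone
Product: 14 [(3R)-3,7-dihydroxy-5-methoxy-2,2-dimethylchroman-8-yl][3-(tosyloxy)phenyl]methanone
Conditions: BCl3 (3 equiv), CH2Cl2, −78 to 0 °C; then H2O
Reagents that add atoms: none
Why: Second chelation-controlled demethylation by BCl3: only the C7 methoxy group is ortho to the C8 ketone and has a methyl group open to chloride attack, whereas the C5 methoxy group is para and O1 is held in ring C; the C3 stereocentre is not involved.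

**Step 9**
Reactants: 14 [(3R)-3,7-dihydroxy-5-methoxy-2,2-dimethylchroman-8-yl][3-(tosyloxy)phenyl]methanone
Product: 15 [(3R)-6-bromo-3,7-dihydroxy-5-methoxy-2,2-dimethylchroman-8-yl][3-(tosyloxy)phenyl]methanone
Conditions: NBS (1.0 equiv), CH2Cl2, −40 to 0 °C
Reagents that add atoms: N-bromosuccinimide, BrN1C(=O)CCC1=O
Why: Electrophilic aromatic bromination at C6, the only unsubstituted position of ring A and ortho to the free phenol; ring B is deactivated by the ketone and the sulfonate.

**Step 10**
Reactants: 16 3-methylbut-2-en-1-ol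
Product: 17 tert-butyl[(3-methylbut-2-en-1-yl)oxy]diphenylsilane
Conditions: TBDPSCl (1.05 equiv), imidazole (2 equiv), DMF, rt
Reagents that add atoms: tert-butyl(chloro)diphenylsilane, CC(C)(C)[Si](Cl)(c1ccccc1)c1ccccc1
Why: Standard silylation of a primary alcohol; the bulky silyl ether should tolerate SeO2, the Grignard reagent and the copper catalyst.

**Step 11**
Reactants: 17 tert-butyl[(3-methylbut-2-en-1-yl)oxy]diphenylsilane
Product: 18 (E)-4-[(tert-butyldiphenylsilyl)oxy]-2-methylbut-2-en-1-ol
Conditions: SeO2 (0.2 equiv), t-BuOOH (2 equiv, in decane), CH2Cl2, rt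
Reagents that add atoms: tert-butyl hydroperoxide, CC(C)(C)OO
Why: SeO2-catalysed allylic oxidation (ene reaction followed by a [2,3]-sigmatropic shift), which is selective for the (E)-methyl group of a gem-dimethyl trisubstituted alkene and so gives the (E)-allylic alcohol.

**Step 12**
Reactants: 18 (E)-4-[(tert-butyldiphenylsilyl)oxy]-2-methylbut-2-en-1-ol
Product: 19 (E)-tert-butyl[(4-chloro-3-methylbut-2-en-1-yl)oxy]diphenylsilane
Conditions: NCS (1.2 equiv), Me2S (1.3 equiv), CH2Cl2, −20 to 0 °C
Reagents that add atoms: N-chlorosuccinimide, ClN1C(=O)CCC1=O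
Why: Corey–Kim chlorination, in which the alkoxysulfonium ion is displaced by chloride in an SN2 reaction without allylic transposition or loss of alkene geometry.

**Step 13**
Reactants: 19 (E)-tert-butyl[(4-chloro-3-methylbut-2-en-1-yl)oxy]diphenylsilane; 20 4-bromo-2-methylbut-1-ene
Product: 22 (S)-tert-butyl{[5-methyl-2-(prop-1-en-2-yl)hex-5-en-1-yl]oxy}diphenylsilane, via Grignard reagent 21 (not isolated)
Conditions: 20, Mg, THF, rt (gives 21); then 19, copper thiophene-2-carboxylate Cu(O2CC4H3S) (3 mol %), BINOL-derived N,N-bis(1-phenylethyl)phosphoramidite (3.3 mol %, single enantiomer), CH2Cl2, −78 °C, slow addition of 21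
Reagents that add atoms: none
Why: Copper-catalysed asymmetric allylic alkylation (anti-SN2′) of a 2-methyl-substituted allylic chloride with a Grignard reagent, in which the chiral phosphoramidite–copper complex selects one face of the γ-carbon and so sets the new stereocentre (S) while the double bond moves to give the isopropenyl group.

**Step 14**
Reactants: 22 (S)-tert-butyl{[5-methyl-2-(prop-1-en-2-yl)hex-5-en-1-yl]oxy}diphenylsilane
Product: 23 (S)-5-methyl-2-(prop-1-en-2-yl)hex-5-en-1-ol
Conditions: Bu4NF (1.2 equiv), THF, rt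
Reagents that add atoms: none
Why: Fluoride-induced desilylation, which does not touch the alkenes or the stereocentre.

**Step 15**
Reactants: 23 (S)-5-methyl-2-(prop-1-en-2-yl)hex-5-en-1-ol
Product: 24 (S)-1-iodo-5-methyl-2-(prop-1-en-2-yl)hex-5-ene
Conditions: I2 (1.2 equiv), PPh3 (1.2 equiv), imidazole (1.5 equiv), CH2Cl2, 0 °C, dark
Reagents that add atoms: iodine, II
Why: Appel-type (Garegg–Samuelsson) iodination by SN2 displacement of the alkoxyphosphonium ion at the primary carbon, one atom away from the stereocentre, which therefore stays intact.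

**Step 16**
Reactants: 24 (S)-1-iodo-5-methyl-2-(prop-1-en-2-yl)hex-5-ene; 15 [(3R)-6-bromo-3,7-dihydroxy-5-methoxy-2,2-dimethylchroman-8-yl][3-(tosyloxy)phenyl]methanone
Product: 27 {(3R)-3,7-dihydroxy-5-methoxy-2,2-dimethyl-6-[(2R)-5-methyl-2-(prop-1-en-2-yl)hex-5-en-1-yl]chroman-8-yl}[3-(tosyloxy)phenyl]methanone, via alkyllithium 25 (not isolated), via borinate 26 (not isolated)
Conditions: 24 (1.5 equiv), t-BuLi (3.1 equiv), Et2O, −78 °C; B-methoxy-9-BBN (1.7 equiv), THF, −78 °C to rt; then 15, Pd(OAc)2 (5 mol %), 2-dicyclohexylphosphino-2′,6′-dimethoxybiphenyl (SPhos, 10 mol %), K3PO4 (3 M aq.), DMF, 60 °C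
Reagents that add atoms: none
Why: B-alkyl Suzuki–Miyaura coupling in which lithium–iodine exchange and trapping with B-methoxy-9-BBN give a borinate that transfers its primary alkyl group to palladium; no radical arises at the homoallylic carbon, so the alkenes and the β-stereocentre should stay intact (its descriptor changes from S to R only through the priority rules).

**Step 17**
Reactants: 27 {(3R)-3,7-dihydroxy-5-methoxy-2,2-dimethyl-6-[(2R)-5-methyl-2-(prop-1-en-2-yl)hex-5-en-1-yl]chroman-8-yl}[3-(tosyloxy)phenyl]methanone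
Product: 28 {(3R)-3,7-dihydroxy-5-methoxy-2,2-dimethyl-6-[(2R)-5-methyl-2-(prop-1-en-2-yl)hex-5-en-1-yl]chroman-8-yl}(3-hydroxyphenyl)methanone
Conditions: KOH (5 equiv), MeOH/THF/H2O, 60 °C; then aq. HCl to pH 5
Reagents that add atoms: none
Why: Hydroxide attacks sulfur of the aryl sulfonate (S–O cleavage) and frees the ring B phenol; the chelated phenol, the chromanol, the 1,1-disubstituted alkenes and the benzophenone are stable to base, and no acid meets the alkenes.

**Compound list**
1 | 3-hydroxybenzoic acid | OC(=O)c1cccc(O)c1 | starting material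
2 | 3-(tosyloxy)benzoic acid | OC(=O)c1cccc(OS(=O)(=O)c2ccc(C)cc2)c1 | intermediate
3 | 1,3,5-trimethoxybenzene | COc1cc(OC)cc(OC)c1 | starting material
4 | 3-(tosyloxy)benzoyl chloride | ClC(=O)c1cccc(OS(=O)(=O)c2ccc(C)cc2)c1 | intermediate (not isolated)
5 | (2,4,6-trimethoxyphenyl)[3-(tosyloxy)phenyl]methanone | COc1cc(OC)c(C(=O)c2cccc(OS(=O)(=O)c3ccc(C)cc3)c2)c(OC)c1 | intermediate
6 | (2-hydroxy-4,6-dimethoxyphenyl)[3-(tosyloxy)phenyl]methanone | COc1cc(O)c(C(=O)c2cccc(OS(=O)(=O)c3ccc(C)cc3)c2)c(OC)c1 | intermediate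
7 | 2-hydroxy-4,6-dimethoxy-3-[3-(tosyloxy)benzoyl]benzaldehyde | O=Cc1c(O)c(C(=O)c2cccc(OS(=O)(=O)c3ccc(C)cc3)c2)c(OC)cc1OC | intermediate
8 | 3-methylbut-2-enal | CC(C)=CC=O | starting material
9 | 4,6-dimethoxy-2-[(2-methyl-4-oxobutan-2-yl)oxy]-3-[3-(tosyloxy)benzoyl]benzaldehyde (oxa-Michael adduct) | O=CCC(C)(C)Oc1c(C=O)c(OC)cc(OC)c1C(=O)c1cccc(OS(=O)(=O)c2ccc(C)cc2)c1 | intermediate (not isolated)
10 | 5,7-dimethoxy-2,2-dimethyl-8-[3-(tosyloxy)benzoyl]-2H-chromene-3-carbaldehyde | COc1cc(OC)c(C(=O)c2cccc(OS(=O)(=O)c3ccc(C)cc3)c2)c2c1C=C(C=O)C(C)(C)O2 | intermediate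
11 | 5,7-dimethoxy-2,2-dimethyl-8-[3-(tosyloxy)benzoyl]-2H-chromen-3-yl formate | COc1cc(OC)c(C(=O)c2cccc(OS(=O)(=O)c3ccc(C)cc3)c2)c2c1C=C(OC=O)C(C)(C)O2 | intermediate (not isolated)
12 | 5,7-dimethoxy-2,2-dimethyl-8-[3-(tosyloxy)benzoyl]chroman-3-one | COc1cc(OC)c(C(=O)c2cccc(OS(=O)(=O)c3ccc(C)cc3)c2)c2c1CC(=O)C(C)(C)O2 | intermediate
13 | [(3R)-3-hydroxy-5,7-dimethoxy-2,2-dimethylchroman-8-yl][3-(tosyloxy)phenyl]methanone | COc1cc(OC)c(C(=O)c2cccc(OS(=O)(=O)c3ccc(C)cc3)c2)c2c1C[C@@H](O)C(C)(C)O2 | intermediate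
14 | [(3R)-3,7-dihydroxy-5-methoxy-2,2-dimethylchroman-8-yl][3-(tosyloxy)phenyl]methanone | COc1cc(O)c(C(=O)c2cccc(OS(=O)(=O)c3ccc(C)cc3)c2)c2c1C[C@@H](O)C(C)(C)O2 | intermediate
15 | [(3R)-6-bromo-3,7-dihydroxy-5-methoxy-2,2-dimethylchroman-8-yl][3-(tosyloxy)phenyl]methanone | COc1c(Br)c(O)c(C(=O)c2cccc(OS(=O)(=O)c3ccc(C)cc3)c2)c2c1C[C@@H](O)C(C)(C)O2 | intermediate
16 | 3-methylbut-2-en-1-ol | CC(C)=CCO | starting material
17 | tert-butyl[(3-methylbut-2-en-1-yl)oxy]diphenylsilane | CC(C)=CCO[Si](c1ccccc1)(c1ccccc1)C(C)(C)C | intermediate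
18 | (E)-4-[(tert-butyldiphenylsilyl)oxy]-2-methylbut-2-en-1-ol | OC/C(C)=C/CO[Si](c1ccccc1)(c1ccccc1)C(C)(C)C | intermediate
19 | (E)-tert-butyl[(4-chloro-3-methylbut-2-en-1-yl)oxy]diphenylsilane | ClC/C(C)=C/CO[Si](c1ccccc1)(c1ccccc1)C(C)(C)C | intermediate
20 | 4-bromo-2-methylbut-1-ene | CC(=C)CCBr | starting material
21 | (3-methylbut-3-en-1-yl)magnesium bromide | CC(=C)CC[Mg]Br | intermediate (not isolated)
22 | (S)-tert-butyl{[5-methyl-2-(prop-1-en-2-yl)hex-5-en-1-yl]oxy}diphenylsilane | C=C(C)CC[C@H](CO[Si](c1ccccc1)(c1ccccc1)C(C)(C)C)C(C)=C | intermediate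
23 | (S)-5-methyl-2-(prop-1-en-2-yl)hex-5-en-1-ol | C=C(C)CC[C@H](CO)C(C)=C | intermediate
24 | (S)-1-iodo-5-methyl-2-(prop-1-en-2-yl)hex-5-ene | C=C(C)CC[C@H](CI)C(C)=C | intermediate
25 | (S)-[5-methyl-2-(prop-1-en-2-yl)hex-5-en-1-yl]lithium | C=C(C)CC[C@H](C[Li])C(C)=C | intermediate (not isolated)
26 | lithium (S)-B-methoxy-B-[5-methyl-2-(prop-1-en-2-yl)hex-5-en-1-yl]-9-borabicyclo[3.3.1]nonan-9-uide | C=C(C)CC[C@H](C[B-]1(OC)C2CCCC1CCC2)C(C)=C.[Li+] | intermediate (not isolated)
27 | {(3R)-3,7-dihydroxy-5-methoxy-2,2-dimethyl-6-[(2R)-5-methyl-2-(prop-1-en-2-yl)hex-5-en-1-yl]chroman-8-yl}[3-(tosyloxy)phenyl]methanone | C=C(C)CC[C@H](Cc1c(O)c(C(=O)c2cccc(OS(=O)(=O)c3ccc(C)cc3)c2)c2c(c1OC)C[C@@H](O)C(C)(C)O2)C(=C)C | intermediate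
28 | {(3R)-3,7-dihydroxy-5-methoxy-2,2-dimethyl-6-[(2R)-5-methyl-2-(prop-1-en-2-yl)hex-5-en-1-yl]chroman-8-yl}(3-hydroxyphenyl)methanone | C=C(C)CC[C@H](Cc1c(O)c(C(=O)c2cccc(O)c2)c2c(c1OC)C[C@@H](O)C(C)(C)O2)C(=C)C | target

**Step count and risks**
Total step count: 17 (11 on the main line, 6 for the side-chain fragment).
Longest linear sequence: 11 steps (steps 1 to 9, then 16 and 17).

The three steps most likely to fail:

(1) Step 5, the key step. The phenoxide of 7 is chelated and flanked by two acyl groups. It may add too slowly to the β,β-disubstituted enal, so that enal self-condensation and vinylogous aldol addition at the formyl group consume the material before ring C closes. The fallback sets out from 7 and uses a much stronger Michael acceptor. With 2-methyl-1-nitroprop-1-ene and DABCO in THF at 40 °C, oxa-Michael addition, intramolecular Henry reaction (again closing ring C through C3–C4) and dehydration should give 5,7-dimethoxy-2,2-dimethyl-3-nitro-8-[3-(tosyloxy)benzoyl]-2H-chromene F1. Iron powder in acetic acid at 80 °C (reduction of the nitroalkene to the oxime/enamine stage and hydrolysis) then comes back to the route at ketone 12.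

(2) Step 16. Oxidative addition and transmetalation may be slow at the di-ortho-substituted aryl bromide that carries an ortho phenoxide, so that protodeboronation and β-hydride loss of the alkylborane win. The fallback sets out from 15 and 24, masks both hydroxy groups and changes the nucleophile to an organozinc, which needs no base or water. TBSOTf and 2,6-lutidine in CH2Cl2 convert 15 into the bis(tert-butyldimethylsilyl) ether F2. Iodide 24 is treated with t-BuLi at −78 °C and then ZnCl2 to give the alkylzinc chloride F3. Negishi coupling of F2 with F3 (Pd(OAc)2, 2-dicyclohexylphosphino-2′,6′-bis(dimethylamino)biphenyl, THF, 40 °C) should give the coupled bis(silyl ether) F4. Bu4NF in THF then comes back to the route at 27.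

(3) Step 13. Facial selectivity may be poor, or direct SN2 substitution may compete (loss of regiocontrol), because the γ-carbon carries a bulky silyloxymethyl group. The fallback sets out from 20 and replaces catalyst control by auxiliary control. NaI in acetone converts 20 into 4-iodo-2-methylbut-1-ene F5. Commercial (S)-4-benzyloxazolidin-2-one is acylated (n-BuLi, then 3-methylbut-2-enoyl chloride) to (S)-4-benzyl-3-(3-methylbut-2-enoyl)oxazolidin-2-one F6. γ-Deprotonation with NaN(SiMe3)2 in THF at −78 °C gives the chelated dienolate, which is alkylated at the α-carbon by F5 on the face away from the benzyl group. This deconjugative Evans alkylation should give (S)-4-benzyl-3-[(2S)-5-methyl-2-(prop-1-en-2-yl)hex-5-enoyl]oxazolidin-2-one F7. LiBH4 in Et2O with one equivalent of water cleaves the auxiliary reductively and comes back to the route at alcohol 23.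

**Further compounds**
F1 | step 5 | 5,7-dimethoxy-2,2-dimethyl-3-nitro-8-[3-(tosyloxy)benzoyl]-2H-chromene | COc1cc(OC)c(C(=O)c2cccc(OS(=O)(=O)c3ccc(C)cc3)c2)c2c1C=C([N+](=O)[O-])C(C)(C)O2
F2 | step 16 | {(3R)-6-bromo-3,7-bis[(tert-butyldimethylsilyl)oxy]-5-methoxy-2,2-dimethylchroman-8-yl}[3-(tosyloxy)phenyl]methanone | COc1c(Br)c(O[Si](C)(C)C(C)(C)C)c(C(=O)c2cccc(OS(=O)(=O)c3ccc(C)cc3)c2)c2c1C[C@@H](O[Si](C)(C)C(C)(C)C)C(C)(C)O2
F3 | step 16 | (S)-[5-methyl-2-(prop-1-en-2-yl)hex-5-en-1-yl]zinc chloride | C=C(C)CC[C@H](C[Zn]Cl)C(C)=C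
F4 | step 16 | {(3R)-3,7-bis[(tert-butyldimethylsilyl)oxy]-5-methoxy-2,2-dimethyl-6-[(2R)-5-methyl-2-(prop-1-en-2-yl)hex-5-en-1-yl]chroman-8-yl}[3-(tosyloxy)phenyl]methanone | C=C(C)CC[C@H](Cc1c(O[Si](C)(C)C(C)(C)C)c(C(=O)c2cccc(OS(=O)(=O)c3ccc(C)cc3)c2)c2c(c1OC)C[C@@H](O[Si](C)(C)C(C)(C)C)C(C)(C)O2)C(=C)C
F5 | step 13 | 4-iodo-2-methylbut-1-ene | CC(=C)CCI
F6 | step 13 | (S)-4-benzyl-3-(3-methylbut-2-enoyl)oxazolidin-2-one | CC(C)=CC(=O)N1[C@@H](Cc2ccccc2)COC1=O
F7 | step 13 | (S)-4-benzyl-3-[(2S)-5-methyl-2-(prop-1-en-2-yl)hex-5-enoyl]oxazolidin-2-one | C=C(C)CC[C@H](C(=O)N1[C@@H](Cc2ccccc2)COC1=O)C(C)=C
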